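**Plan**
- Feature (eremophilane numbering): the angular methyl C14 sits on C5 of the ring-fusion bond C5–C10, and the carbons flanking that bond, C4 (ring A) and C9 (ring B), can both carry oxygen. A 4,9-dioxygenated octal-5(10)-ene is therefore C2-symmetric, so C14 can be put on as a CH2 across C5=C10 and set free by cutting C10–C14.
- Retrosynthetic cuts, in order: O–acyl at C9 and C2; C7–C11 (epoxide opening); C4–C15 with a 1,3-shift of oxygen from C2 back to C4; C10–C14 (cyclopropane opening); C5–C14 and C10–C14 together (cyclopropanation); the two carbinol C–H bonds at C4 and C9 (catalytic reduction).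
- Forward: a bought decalin is taken to the ene-dione and the C2 diol; the cyclopropane closes in step 4 and is opened in step 7 to leave the C5 methyl; then ring B oxygens with the trans fusion, ring A methyl and C2 oxygen, the isopropenyl group, and the two esters.
- Stereochemistry: the catalyst sets the C4 and C9 carbinols, and these deliver CH2 to the β-face (C5). The C5 methyl then governs C10 (dissolving-metal reduction), C9 (α-face enol ether oxidation), C8 and C7 (α-epoxide, trans-diaxial opening), C4 (α-face hydrogenation) and C2 (equatorial hydride).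

Key step: step 4

Numbering: eremophilane locants are used from compound 12 on (ring A = C1–C5, C10; ring B = C5–C10; C14 on C5, C15 on C4, C11–C13 isopropenyl); β is the face of C14; "tetranor" and "trinor" names lack C11–C13 and C15, or C11–C13.
Assumption: in the oxazaborolidine model the fully substituted alkenyl carbon is taken as the large group at each carbonyl, so the (R)-catalyst is expected to give the (S)-carbinols; diol 1 is used as the commercial mixture of stereoisomers, which all converge at 5.

Step 1
Reactants: 1 decahydronaphthalene-1,5-diol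
Product: 3 octahydronaphthalene-1,5-dione, via hydroxy ketone 2 (not isolated)
Conditions: TEMPO (cat.), KBr (cat.), NaOCl, NaHCO3, CH2Cl2/H2O, 0 °C
Reagents that add atoms: none
Why: TEMPO-catalysed hypochlorite oxidation of both secondary carbinols should give the diketone from every stereoisomer of 1, and the ring-fusion configuration is erased in step 2.

Step 2
Reactants: 3 octahydronaphthalene-1,5-dione
Product: 5 3,4,7,8-tetrahydronaphthalene-1,5(2H,6H)-dione, via bromo diketone 4 (not isolated)
Conditions: Br2 (1.0 equiv), AcOH, 15 °C; then Et3N, CH2Cl2, 0 → 25 °C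
Reagents that add atoms: none
Why: Acid-catalysed α-bromination should go through the more substituted enol to the ring-fusion carbon, and the amine then removes HBr with the neighbouring fusion C–H that is α to the second carbonyl (α-bromination/dehydrobromination), giving the tetrasubstituted, doubly conjugated alkene.

Step 3
Reactants: 5 3,4,7,8-tetrahydronaphthalene-1,5(2H,6H)-dione
Product: 7 (1S,5S)-1,2,3,4,5,6,7,8-octahydronaphthalene-1,5-diol, via hydroxy enone 6 (not isolated)
Conditions: (R)-Me-CBS oxazaborolidine (0.3 equiv), BH3·SMe2, THF, −20 °C; MeOH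
Reagents that add atoms: none
Why: Corey–Bakshi–Shibata reduction should deliver hydride to the same heterotopic face of both enone carbonyls (alkenyl carbon as large group) so that both carbinols are S, and since the minor pathway ends mainly in the separable meso diol the C2 diol should be enriched.

Step 4
Reactants: 7 (1S,5S)-1,2,3,4,5,6,7,8-octahydronaphthalene-1,5-diol; 8 diiodomethane
Product: 9 (1R,2S,6R,7S)-tricyclo[4.4.1.0^1,6]undecane-2,7-diol
Conditions: Et2Zn (5 equiv), CH2I2 (10 equiv), CH2Cl2, 0 → 25 °C
Reagents that add atoms: diiodomethane, ICI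
Why: In this Simmons–Smith cyclopropanation (Furukawa variant) diethylzinc should turn both allylic hydroxyls into zinc alkoxides that hold the iodomethylzinc carbenoid, and the methylene is passed to the C5=C10 alkene through a concerted butterfly transition state, so C5–C14 and C10–C14 form together. The closest known reaction is the hydroxyl-directed cyclopropanation of octal-9(10)-en-1-ols and other tetrasubstituted cyclic allylic alcohols. The three-membered ring closes by a concerted [2+1] addition, not by a stepwise exo or endo closure, and it turns the octalin into a [4.4.1]propellane. The new stereocentres C5 and C10 are controlled by the C4 and C9 carbinols, which lie on the same face of the alkene (C2 axis through the midpoint of C5=C10) and reinforce each other, so the methylene should come from the β-face. The only selectivity needed is facial, since there is one alkene and both ends are equivalent; the double alkoxide delivery to an electron-rich, otherwise unbiased alkene secures it. The product keeps the C2 axis, which makes its two hydroxyls homotopic for step 5.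

Step 5
Reactants: 9 (1R,2S,6R,7S)-tricyclo[4.4.1.0^1,6]undecane-2,7-diol
Product: 10 mono-TBS ether of 9
Conditions: TBSCl (1.0 equiv), imidazole, DMF, 25 °C
Reagents that add atoms: tert-butyldimethylsilyl chloride, CC(C)(C)[Si](C)(C)Cl
Why: Silylation of one of two homotopic hydroxyls can give only one mono-ether, and the statistical diol and bis-ether fractions would be recycled.

Step 6
Reactants: 10 mono-TBS ether of 9
Product: 11 O-phenyl thionocarbonate of 10
Conditions: PhOC(S)Cl, pyridine, DMAP (cat.), CH2Cl2, 25 °C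
Reagents that add atoms: O-phenyl chlorothionoformate, S=C(Cl)Oc1ccccc1
Why: Acylation of the remaining cyclopropyl carbinol (C9–OH) should give the thionocarbonate needed for Barton–McCombie radical generation.

Step 7
Reactants: 11 O-phenyl thionocarbonate of 10
Product: 12 4β-(tert-butyldimethylsilyloxy)-11,12,13,15-tetranoreremophil-9-ene
Conditions: Bu3SnH, AIBN (cat.), toluene, 90 °C
Reagents that add atoms: none
Why: Barton–McCombie generation of the C9 radical should be followed by cyclopropylcarbinyl ring opening of the exocyclic C10–C14 bond, which overlaps with the radical orbital far better than the ring-fusion C5–C10 bond, and the primary radical takes hydrogen from the stannane, so C14 becomes the C5 methyl and C9=C10 appears while C4 and C5 keep their configuration.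

Step 8
Reactants: 12 4β-(tert-butyldimethylsilyloxy)-11,12,13,15-tetranoreremophil-9-ene
Product: 13 4β-(tert-butyldimethylsilyloxy)-11,12,13,15-tetranoreremophil-9-en-8-one
Conditions: Rh2(cap)4 (1 mol%), t-BuOOH, K2CO3, CH2Cl2, 25 °C
Reagents that add atoms: tert-butyl hydroperoxide, CC(C)(C)OO
Why: In this dirhodium caprolactamate/hydroperoxide allylic oxidation the peroxyl radical should abstract the C8–H that gives the allyl radical with a tertiary terminus, and oxygen ends on the secondary terminus as in the oxidation of steroid 5-enes to 7-ketones, giving the β,β-disubstituted enone.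

Step 9
Reactants: 13 4β-(tert-butyldimethylsilyloxy)-11,12,13,15-tetranoreremophil-9-en-8-one
Product: 15 4β-(tert-butyldimethylsilyloxy)-8-(triisopropylsilyloxy)-10αH-11,12,13,15-tetranoreremophil-8-ene, via lithium enolate 14 (not isolated)
Conditions: Li (2.5 equiv), t-BuOH (1.0 equiv), NH3(l)/THF, −78 °C; isoprene; NH3 off; TIPSOTf, Et3N, THF, −78 → 0 °C
Reagents that add atoms: triisopropylsilyl trifluoromethanesulfonate, CC(C)[Si](C(C)C)(C(C)C)OS(=O)(=O)C(F)(F)F
Why: In the dissolving-metal (Birch-type) enone reduction the β-carbanion at C10 should be protonated axially on the α-face to give the trans ring fusion, as 4-en-3-one steroids give 5α products, and the regiospecific Δ8 lithium enolate is O-silylated (reductive silylation).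

Step 10
Reactants: 15 4β-(tert-butyldimethylsilyloxy)-8-(triisopropylsilyloxy)-10αH-11,12,13,15-tetranoreremophil-8-ene
Product: 17 4β-(tert-butyldimethylsilyloxy)-9α-(triisopropylsilyloxy)-10αH-11,12,13,15-tetranoreremophilan-8-one, via silyloxy epoxide 16 (not isolated)
Conditions: mCPBA, NaHCO3, CH2Cl2, −20 → 25 °C
Reagents that add atoms: 3-chloroperoxybenzoic acid, O=C(OO)c1cccc(Cl)c1
Why: In this Rubottom oxidation the peracid should epoxidise the enol ether on the α-face, because the β-face at C9 is syn-axial to the C5 methyl, and opening with 1,4-silyl migration gives the equatorial 9α-silyloxy ketone.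

Step 11
Reactants: 17 4β-(tert-butyldimethylsilyloxy)-9α-(triisopropylsilyloxy)-10αH-11,12,13,15-tetranoreremophilan-8-one
Product: 19 4β-(tert-butyldimethylsilyloxy)-9α-(triisopropylsilyloxy)-10αH-11,12,13,15-tetranoreremophil-7-en-8-yl trifluoromethanesulfonate, via potassium enolate 18 (not isolated)
Conditions: KHMDS, THF, −78 °C; N-(5-chloro-2-pyridyl)triflimide, −78 → −20 °C
Reagents that add atoms: N-(5-chloro-2-pyridyl)bis(trifluoromethanesulfonimide), FC(F)(F)S(=O)(=O)N(c1ccc(Cl)cn1)S(=O)(=O)C(F)(F)F
Why: Kinetic deprotonation should take place at the C7 methylene, since the C9–H is hindered and deactivated by the silyloxy group, and the enolate is O-triflated (enol triflate formation).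

Step 12
Reactants: 19 4β-(tert-butyldimethylsilyloxy)-9α-(triisopropylsilyloxy)-10αH-11,12,13,15-tetranoreremophil-7-en-8-yl trifluoromethanesulfonate
Product: 20 4β-(tert-butyldimethylsilyloxy)-9α-(triisopropylsilyloxy)-10αH-11,12,13,15-tetranoreremophil-7-ene
Conditions: Pd(OAc)2 (5 mol%), PPh3, HCO2H, Bu3N, DMF, 60 °C
Reagents that add atoms: none
Why: Palladium-catalysed formate reduction of the enol triflate should replace OTf by H and leave both silyl ethers and the new C7=C8 alkene intact.

Step 13
Reactants: 20 4β-(tert-butyldimethylsilyloxy)-9α-(triisopropylsilyloxy)-10αH-11,12,13,15-tetranoreremophil-7-ene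
Product: 21 9α-(triisopropylsilyloxy)-10αH-11,12,13,15-tetranoreremophil-7-en-4β-ol
Conditions: HF·pyridine, pyridine, THF, 0 → 25 °C
Reagents that add atoms: none
Why: Buffered HF·pyridine should cleave the secondary TBS ether well before the bulkier TIPS ether (selective desilylation).

Step 14
Reactants: 21 9α-(triisopropylsilyloxy)-10αH-11,12,13,15-tetranoreremophil-7-en-4β-ol
Product: 23 9α-(triisopropylsilyloxy)-10αH-11,12,13,15-tetranoreremophila-2,7-dien-4-one, via saturated ketone 22 (not isolated)
Conditions: IBX (4 equiv), DMSO/toluene, 70 °C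
Reagents that add atoms: none
Why: IBX should oxidise the carbinol to the ketone and then dehydrogenate it through its only possible enol, toward C3 because C5 is quaternary (one-pot alcohol-to-enone oxidation).

Step 15
Reactants: 23 9α-(triisopropylsilyloxy)-10αH-11,12,13,15-tetranoreremophila-2,7-dien-4-one
Product: 24 9α-(triisopropylsilyloxy)-10αH-11,12,13-trinoreremophila-2,7-dien-4β-ol
Conditions: MeLi, Et2O, −78 °C; H2O
Reagents that add atoms: methyllithium, [Li]C
Why: 1,2-Addition of methyllithium to the enone carbonyl should bring in C15 from the face opposite the C5 methyl, and the new carbinol centre is lost in the next step.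

Step 16
Reactants: 24 9α-(triisopropylsilyloxy)-10αH-11,12,13-trinoreremophila-2,7-dien-4β-ol
Product: 25 9α-(triisopropylsilyloxy)-10αH-11,12,13-trinoreremophila-3,7-dien-2-one
Conditions: PCC, Celite, CH2Cl2, 25 °C
Reagents that add atoms: pyridinium chlorochromate (supplies the C2 carbonyl oxygen), [O-][Cr](=O)(=O)Cl.c1cc[nH+]cc1
Why: In this Babler–Dauben oxidative transposition the chromate ester of the tertiary allylic alcohol should undergo a [3,3] shift to C2 and be oxidised to the β-methyl enone.

Step 17
Reactants: 25 9α-(triisopropylsilyloxy)-10αH-11,12,13-trinoreremophila-3,7-dien-2-one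
Product: 26 7α,8α-epoxy-9α-(triisopropylsilyloxy)-10αH-11,12,13-trinoreremophil-3-en-2-one
Conditions: mCPBA, NaHCO3, CH2Cl2, 0 °C
Reagents that add atoms: 3-chloroperoxybenzoic acid, O=C(OO)c1cccc(Cl)c1
Why: Prilezhaev epoxidation should pick the electron-rich C7=C8 alkene over the enone and come from the α-face, since the β-face is shielded by the axial C5 methyl (as steroid 2-enes give 2α,3α-epoxides) and the 9α-silyloxy group is pseudo-equatorial.

Step 18
Reactants: 26 7α,8α-epoxy-9α-(triisopropylsilyloxy)-10αH-11,12,13-trinoreremophil-3-en-2-one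
Product: 27 7α,8α-epoxy-9α-(triisopropylsilyloxy)-10αH-11,12,13-trinoreremophilan-2-one
Conditions: H2 (1 atm), 10% Pd/C, EtOAc, 25 °C
Reagents that add atoms: none
Why: Heterogeneous hydrogenation should add H2 to C3=C4 from the α-face, opposite the adjacent axial C5 methyl, which makes the C4 methyl β and equatorial (cis to C14).

Step 19
Reactants: 27 7α,8α-epoxy-9α-(triisopropylsilyloxy)-10αH-11,12,13-trinoreremophilan-2-one
Product: 28 7α,8α-epoxy-9α-(triisopropylsilyloxy)-10αH-11,12,13-trinoreremophilan-2α-ol
Conditions: L-Selectride, THF, −78 °C; H2O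
Reagents that add atoms: none
Why: The bulky hydride should attack the C2 ketone from the equatorial direction and give the axial 2α-alcohol, as 3-keto-5α-steroids give 3α-ols.

Step 20
Reactants: 28 7α,8α-epoxy-9α-(triisopropylsilyloxy)-10αH-11,12,13-trinoreremophilan-2α-ol; 29 isopropenylmagnesium bromide
Product: 30 9α-(triisopropylsilyloxy)-10αH-eremophil-11-ene-2α,8α-diol
Conditions: 29 (4 equiv), CuI (20 mol%), THF, −30 → 0 °C; aq. NH4Cl
Reagents that add atoms: isopropenylmagnesium bromide, C=C(C)[Mg]Br
Why: Copper-catalysed Grignard opening of the epoxide should follow the Fürst–Plattner rule, with SN2 attack at C7 from the β-face (trans-diaxial, as 2α,3α-epoxy-5α-steroids give 2β-substituted 3α-ols), which sets C7 by inversion and leaves the 8α-hydroxyl, while the C2 alkoxide uses up one equivalent of reagent.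

Step 21
Reactants: 30 9α-(triisopropylsilyloxy)-10αH-eremophil-11-ene-2α,8α-diol
Product: 31 2α-acetoxy-9α-(triisopropylsilyloxy)-10αH-eremophil-11-en-8α-ol
Conditions: Ac2O, pyridine, 0 → 25 °C
Reagents that add atoms: acetic anhydride, CC(=O)OC(C)=O
Why: Mild acetylation should take the accessible 2α-hydroxyl, while the 8α-hydroxyl is shut in between the TIPS ether and the isopropenyl-bearing carbon.

Step 22
Reactants: 31 2α-acetoxy-9α-(triisopropylsilyloxy)-10αH-eremophil-11-en-8α-ol
Product: 32 2α-acetoxy-10αH-eremophil-11-ene-8α,9α-diol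
Conditions: HF·pyridine, MeCN, 25 °C
Reagents that add atoms: none
Why: Unbuffered HF·pyridine should cleave the TIPS ether (fluoride desilylation) without touching the acetate or the alkene.

Step 23
Reactants: 32 2α-acetoxy-10αH-eremophil-11-ene-8α,9α-diol; 33 angelic acid
Product: 35 2α-acetoxy-8α-hydroxy-10αH-eremophil-11-en-9α-yl angelate, via mixed anhydride 34 (not isolated)
Conditions: 33, 2,4,6-trichlorobenzoyl chloride, Et3N, toluene, 25 °C; then 32, toluene, 75 °C
Reagents that add atoms: angelic acid, C/C=C(/C)C(=O)O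
Why: Yamaguchi-type acylation with the mixed anhydride and no DMAP should keep the Z geometry, and the equatorial 9α-hydroxyl should react before the axial 8α-hydroxyl that sits next to the axial isopropenyl group.

**Compound list**
1 | decahydronaphthalene-1,5-diol (commercial mixture of stereoisomers) | OC1CCCC2C(O)CCCC12 | starting material
2 | 5-hydroxyoctahydronaphthalen-1(2H)-one (not isolated) | O=C1CCCC2C(O)CCCC12 | intermediate
3 | octahydronaphthalene-1,5-dione (cis/trans mixture) | O=C1CCCC2C(=O)CCCC12 | intermediate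
4 | 8a-bromooctahydronaphthalene-1,5-dione (not isolated) | O=C1CCCC2C(=O)CCCC12Br | intermediate
5 | 3,4,7,8-tetrahydronaphthalene-1,5(2H,6H)-dione | O=C1CCCC2=C1CCCC2=O | intermediate
6 | (5S)-5-hydroxy-3,4,5,6,7,8-hexahydronaphthalen-1(2H)-one (not isolated) | O=C1CCCC2=C1CCC[C@@H]2O | intermediate
7 | (1S,5S)-1,2,3,4,5,6,7,8-octahydronaphthalene-1,5-diol (C2-symmetric, both OH on one face) | O[C@H]1CCCC2=C1CCC[C@@H]2O | intermediate
8 | diiodomethane | ICI | starting material
9 | (1R,2S,6R,7S)-tricyclo[4.4.1.0^1,6]undecane-2,7-diol (C2-symmetric, both OH on the face of the C11 methylene) | O[C@H]1CCC[C@@]23C[C@@]12CCC[C@@H]3O | intermediate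
10 | (1R,2S,6R,7S)-7-(tert-butyldimethylsilyloxy)tricyclo[4.4.1.0^1,6]undecan-2-ol | O[C@H]1CCC[C@@]23C[C@@]12CCC[C@@H]3O[Si](C)(C)C(C)(C)C | intermediate
11 | O-[(1R,2S,6R,7S)-7-(tert-butyldimethylsilyloxy)tricyclo[4.4.1.0^1,6]undecan-2-yl] O-phenyl carbonothioate | S=C(Oc1ccccc1)O[C@H]1CCC[C@@]23C[C@@]12CCC[C@@H]3O[Si](C)(C)C(C)(C)C | intermediate
12 | 4β-(tert-butyldimethylsilyloxy)-11,12,13,15-tetranoreremophil-9-ene [(1S,8aS)-1-silyloxy-8a-methyl-1,2,3,4,6,7,8,8a-octahydronaphthalene] | CC(C)(C)[Si](C)(C)O[C@H]1CCCC2=CCCC[C@]12C | intermediate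
13 | 4β-(tert-butyldimethylsilyloxy)-11,12,13,15-tetranoreremophil-9-en-8-one | CC(C)(C)[Si](C)(C)O[C@H]1CCCC2=CC(=O)CC[C@]12C | intermediate
14 | lithium Δ8-enolate of 4β-(tert-butyldimethylsilyloxy)-10αH-11,12,13,15-tetranoreremophilan-8-one (not isolated) | CC(C)(C)[Si](C)(C)O[C@H]1CCC[C@H]2C=C(O[Li])CC[C@]12C | intermediate
15 | 4β-(tert-butyldimethylsilyloxy)-8-(triisopropylsilyloxy)-10αH-11,12,13,15-tetranoreremophil-8-ene | CC(C)(C)[Si](C)(C)O[C@H]1CCC[C@H]2C=C(O[Si](C(C)C)(C(C)C)C(C)C)CC[C@]12C | intermediate
16 | 8α,9α-epoxide of 15 (not isolated) | CC(C)(C)[Si](C)(C)O[C@H]1CCC[C@H]2[C@@H]3O[C@]3(O[Si](C(C)C)(C(C)C)C(C)C)CC[C@]12C | intermediate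
17 | 4β-(tert-butyldimethylsilyloxy)-9α-(triisopropylsilyloxy)-10αH-11,12,13,15-tetranoreremophilan-8-one | CC(C)(C)[Si](C)(C)O[C@H]1CCC[C@H]2[C@H](O[Si](C(C)C)(C(C)C)C(C)C)C(=O)CC[C@]12C | intermediate
18 | potassium Δ7-enolate of 17 (not isolated) | CC(C)(C)[Si](C)(C)O[C@H]1CCC[C@H]2[C@H](O[Si](C(C)C)(C(C)C)C(C)C)C(O[K])=CC[C@]12C | intermediate
19 | 4β-(tert-butyldimethylsilyloxy)-9α-(triisopropylsilyloxy)-10αH-11,12,13,15-tetranoreremophil-7-en-8-yl trifluoromethanesulfonate | CC(C)(C)[Si](C)(C)O[C@H]1CCC[C@H]2[C@H](O[Si](C(C)C)(C(C)C)C(C)C)C(OS(=O)(=O)C(F)(F)F)=CC[C@]12C | intermediate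
20 | 4β-(tert-butyldimethylsilyloxy)-9α-(triisopropylsilyloxy)-10αH-11,12,13,15-tetranoreremophil-7-ene | CC(C)(C)[Si](C)(C)O[C@H]1CCC[C@H]2[C@H](O[Si](C(C)C)(C(C)C)C(C)C)C=CC[C@]12C | intermediate
21 | 9α-(triisopropylsilyloxy)-10αH-11,12,13,15-tetranoreremophil-7-en-4β-ol | O[C@H]1CCC[C@H]2[C@H](O[Si](C(C)C)(C(C)C)C(C)C)C=CC[C@]12C | intermediate
22 | 9α-(triisopropylsilyloxy)-10αH-11,12,13,15-tetranoreremophil-7-en-4-one (not isolated) | O=C1CCC[C@H]2[C@H](O[Si](C(C)C)(C(C)C)C(C)C)C=CC[C@]12C | intermediate
23 | 9α-(triisopropylsilyloxy)-10αH-11,12,13,15-tetranoreremophila-2,7-dien-4-one | O=C1C=CC[C@H]2[C@H](O[Si](C(C)C)(C(C)C)C(C)C)C=CC[C@]12C | intermediate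
24 | 9α-(triisopropylsilyloxy)-10αH-11,12,13-trinoreremophila-2,7-dien-4β-ol (4α-methyl expected) | C[C@]1(O)C=CC[C@H]2[C@H](O[Si](C(C)C)(C(C)C)C(C)C)C=CC[C@]12C | intermediate
25 | 9α-(triisopropylsilyloxy)-10αH-11,12,13-trinoreremophila-3,7-dien-2-one | CC1=CC(=O)C[C@H]2[C@H](O[Si](C(C)C)(C(C)C)C(C)C)C=CC[C@]12C | intermediate
26 | 7α,8α-epoxy-9α-(triisopropylsilyloxy)-10αH-11,12,13-trinoreremophil-3-en-2-one | CC1=CC(=O)C[C@H]2[C@H](O[Si](C(C)C)(C(C)C)C(C)C)[C@@H]3O[C@@H]3C[C@]12C | intermediate
27 | 7α,8α-epoxy-9α-(triisopropylsilyloxy)-10αH-11,12,13-trinoreremophilan-2-one (4β-methyl) | C[C@H]1CC(=O)C[C@H]2[C@H](O[Si](C(C)C)(C(C)C)C(C)C)[C@@H]3O[C@@H]3C[C@]12C | intermediate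
28 | 7α,8α-epoxy-9α-(triisopropylsilyloxy)-10αH-11,12,13-trinoreremophilan-2α-ol | C[C@H]1C[C@H](O)C[C@H]2[C@H](O[Si](C(C)C)(C(C)C)C(C)C)[C@@H]3O[C@@H]3C[C@]12C | intermediate
29 | isopropenylmagnesium bromide (prop-1-en-2-ylmagnesium bromide, commercial THF solution) | C=C(C)[Mg]Br | starting material
30 | 9α-(triisopropylsilyloxy)-10αH-eremophil-11-ene-2α,8α-diol (7β-isopropenyl) | C[C@H]1C[C@H](O)C[C@H]2[C@H](O[Si](C(C)C)(C(C)C)C(C)C)[C@H](O)[C@@H](C(C)=C)C[C@]12C | intermediate
31 | 2α-acetoxy-9α-(triisopropylsilyloxy)-10αH-eremophil-11-en-8α-ol | C[C@H]1C[C@H](OC(C)=O)C[C@H]2[C@H](O[Si](C(C)C)(C(C)C)C(C)C)[C@H](O)[C@@H](C(C)=C)C[C@]12C | intermediate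
32 | 2α-acetoxy-10αH-eremophil-11-ene-8α,9α-diol | C[C@H]1C[C@H](OC(C)=O)C[C@H]2[C@H](O)[C@H](O)[C@@H](C(C)=C)C[C@]12C | intermediate
33 | angelic acid [(Z)-2-methylbut-2-enoic acid] | C/C=C(/C)C(=O)O | starting material
34 | angelic 2,4,6-trichlorobenzoic anhydride (not isolated) | C/C=C(/C)C(=O)OC(=O)c1c(Cl)cc(Cl)cc1Cl | intermediate
35 | 2α-acetoxy-8α-hydroxy-10αH-eremophil-11-en-9α-yl angelate (CNP0217919.1) | C[C@H]1C[C@H](OC(C)=O)C[C@H]2[C@H](OC(=O)/C(C)=C\C)[C@H](O)[C@@H](C(C)=C)C[C@]12C | target

**Count and risks**
Total step count: 23. Longest linear sequence: 23 steps (1 → 35); 8, 29 and 33 enter as single-step inputs.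

Steps most likely to fail:

Step 8. Hydrogen abstraction may occur at C1 instead of C8, or the oxidation may run on, so that regioisomeric or over-oxidised enones form. The fallback sets out from 12: dye-sensitised photo-oxygenation (O2, tetraphenylporphyrin, light, CH2Cl2, 0 °C; Schenck ene reaction, which should take the allylic hydrogen at C8 on the more crowded side of the alkene and place oxygen on C10) should give the tertiary allylic hydroperoxide F1. Triphenylphosphine reduces it to the tertiary allylic alcohol F2. Oxidative 1,3-transposition of that alcohol with PCC moves the oxygen to C8 and comes back to the route at 13.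

Step 20. The β-axial approach to C7 is syn to the C5 methyl, so the opening may stall and give way to halohydrin formation by magnesium bromide, Lewis-acid rearrangement of the epoxide, or silyl migration from O9 to the new alkoxide. The fallback sets out from 28 and uses a slim sp-hybridised nucleophile: lithium (trimethylsilyl)acetylide with BF3·OEt2 (THF, −78 °C) should open the epoxide at C7 to the 7β-(trimethylsilylethynyl) 2α,8α-diol F3. K2CO3 in methanol then gives the terminal alkyne F4. Zirconium-catalysed methylalumination (AlMe3, Cp2ZrCl2; Negishi carboalumination) followed by protonolysis turns the ethynyl group into isopropenyl and comes back to the route at 30.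

Step 23. Acylation may reach the axial 8-hydroxyl or both hydroxyls, and the angelate may isomerise to the tiglate on prolonged heating. The fallback sets out from 32: dibutyltin oxide (toluene, reflux, water removed) should give the 8,9-O-dibutylstannylene acetal F5, in which the equatorial O9 is the activated oxygen. It is acylated at 0 °C by angeloyl chloride F6, made from 33 with oxalyl chloride at 0 °C, and hydrolytic work-up comes back to the route at 35.

**Further compounds**
F1 | step 8 | 4β-(tert-butyldimethylsilyloxy)-10-hydroperoxy-11,12,13,15-tetranoreremophil-8-ene (C10 configuration open) | CC(C)(C)[Si](C)(C)O[C@H]1CCCC2(OO)C=CCC[C@]12C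
F2 | step 8 | 4β-(tert-butyldimethylsilyloxy)-11,12,13,15-tetranoreremophil-8-en-10-ol (C10 configuration open) | CC(C)(C)[Si](C)(C)O[C@H]1CCCC2(O)C=CCC[C@]12C
F3 | step 20 | 7β-[(trimethylsilyl)ethynyl]-9α-(triisopropylsilyloxy)-10αH-11,12,13-trinoreremophilane-2α,8α-diol | C[C@H]1C[C@H](O)C[C@H]2[C@H](O[Si](C(C)C)(C(C)C)C(C)C)[C@H](O)[C@@H](C#C[Si](C)(C)C)C[C@]12C
F4 | step 20 | 7β-ethynyl-9α-(triisopropylsilyloxy)-10αH-11,12,13-trinoreremophilane-2α,8α-diol | C[C@H]1C[C@H](O)C[C@H]2[C@H](O[Si](C(C)C)(C(C)C)C(C)C)[C@H](O)[C@@H](C#C)C[C@]12C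
F5 | step 23 | 8,9-O-dibutylstannylene acetal of 32 | C[C@H]1C[C@H](OC(C)=O)C[C@H]2[C@@H]3O[Sn](CCCC)(CCCC)O[C@@H]3[C@@H](C(C)=C)C[C@]12C
F6 | step 23 | angeloyl chloride [(Z)-2-methylbut-2-enoyl chloride] | C/C=C(/C)C(Cl)=O
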